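**Retrosynthetic overview**

- The plan rests on ring B: C1' (bridge carbon), C2' (enol OH), C3' (CMe2), C4' (enol OH), C5' (acetyl-bearing), C6' (C=O). It is an acetylphloroglucinol whose aromaticity has been removed by two methyl groups on C3'.
- Key disconnection: both C3'–CH3 bonds, 10 ⇐ 7 + 2 MeI. No ring is formed anywhere in the route; rings A and B are both bought as phloroglucinols.
- Ring A carries its two phenols as benzyl ethers through the key step and loses them last (11 ⇐ 10). This leaves ring B as the only ionisable ring, so ring A can be neither methylated nor expelled through an ortho-quinone methide under base.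
- The C1'–CH2 bond comes from a Friedel–Crafts benzylation of 2,4,6-trihydroxyacetophenone 6 with the ring A benzylic alcohol 5.
- Alcohol 5 comes from butyrylphloroglucinol 1 by para O-methylation, ring formylation, O-benzylation and aldehyde reduction.

Key step: step 6

Assumption: the target SMILES shows one of the equilibrating enol tautomers of ring B; the route makes this tautomeric compound, which has no stereocentre.

**Step 1**
Reactants: 1 1-(2,4,6-trihydroxyphenyl)butan-1-one
Product: 2 1-(2,6-dihydroxy-4-methoxyphenyl)butan-1-one
Conditions: Me2SO4 (1.05 equiv), K2CO3 (1.1 equiv), acetone, 0 °C → rt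
Reagents that add atoms: dimethyl sulfate, COS(=O)(=O)OC
Why: Williamson-type SN2 O-methylation; the 4-OH is para to the acyl group, is the most acidic and is not chelated, so with one equivalent of a hard methylating agent and a weak base it should be etherified ahead of the two carbonyl-chelated ortho hydroxyls.

**Step 2**
Reactants: 2 1-(2,6-dihydroxy-4-methoxyphenyl)butan-1-one
Product: 3 3-butanoyl-2,4-dihydroxy-6-methoxybenzaldehyde
Conditions: Cl2CHOMe (1.2 equiv), TiCl4 (3 equiv), CH2Cl2, 0 °C → rt; then ice, 1 M HCl
Reagents that add atoms: dichloromethyl methyl ether, COC(Cl)Cl; water, O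
Why: Rieche formylation, an electrophilic aromatic substitution directed ortho to the titanium phenoxide; the two free ring positions of 2 are equivalent and the first formyl group deactivates the ring against a second.

**Step 3**
Reactants: 3 3-butanoyl-2,4-dihydroxy-6-methoxybenzaldehyde
Product: 4 2,4-bis(benzyloxy)-3-butanoyl-6-methoxybenzaldehyde
Conditions: BnBr (2.6 equiv), K2CO3 (3 equiv), DMF, 60 °C
Reagents that add atoms: benzyl bromide, BrCc1ccccc1
Why: Williamson ether synthesis; in DMF with warming both chelated phenoxides should be O-benzylated, and the ring, carrying two carbonyl groups, is too electron-poor for C-benzylation to compete.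

**Step 4**
Reactants: 4 2,4-bis(benzyloxy)-3-butanoyl-6-methoxybenzaldehyde
Product: 5 1-[2,6-bis(benzyloxy)-3-(hydroxymethyl)-4-methoxyphenyl]butan-1-one
Conditions: NaBH4 (1 equiv), THF/MeOH, −20 → 0 °C; then aq. NH4Cl
Reagents that add atoms: none
Why: Chemoselective borohydride reduction; the aldehyde should be reduced far faster than the ketone, which is twisted out of the ring plane and shielded by two ortho benzyloxy groups.

**Step 5**
Reactants: 5 1-[2,6-bis(benzyloxy)-3-(hydroxymethyl)-4-methoxyphenyl]butan-1-one; 6 1-(2,4,6-trihydroxyphenyl)ethan-1-one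
Product: 7 1-{3-[(3-acetyl-2,4,6-trihydroxyphenyl)methyl]-2,6-bis(benzyloxy)-4-methoxyphenyl}butan-1-one
Conditions: 6 (3 equiv), pTsOH·H2O (10 mol%), MeCN, 0 °C → rt
Reagents that add atoms: none
Why: Friedel–Crafts benzylation; catalytic acid should ionise 5 to a benzylic cation stabilised by two ortho and one para alkoxy groups, which is captured at one of the two equivalent free carbons of 6, used in excess to suppress double benzylation.

**Step 6**
Reactants: 7 1-{3-[(3-acetyl-2,4,6-trihydroxyphenyl)methyl]-2,6-bis(benzyloxy)-4-methoxyphenyl}butan-1-one; 8 iodomethane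
Product: 10 2-acetyl-6-{[2,4-bis(benzyloxy)-3-butanoyl-6-methoxyphenyl]methyl}-3,5-dihydroxy-4,4-dimethylcyclohexa-2,5-dien-1-one, via C3'-monomethyl arene 9 (not isolated)
Conditions: NaOMe (4 equiv), MeI (2.1 equiv), MeOH/THF, 0 °C → rt; then 1 M HCl
Reagents that add atoms: iodomethane (8), CI
Why: NaOMe converts ring B of 7, the only ionisable part of the molecule, into a phloroglucinolate di- or trianion whose carbon nucleophilicity is concentrated at its single ring C–H, C3', so a first SN2 attack on MeI followed by proton loss should give the C3'-methyl arene 9. The more electron-rich anion of 9 should attack a second MeI through the same carbon, creating the quaternary C3' and locking ring B as the enolised triketone of 10; this is the alkylative dearomatisation by which acylphloroglucinols are turned into acylfilicinic acids with MeI and alkoxide. No ring is closed and no stereocentre is created, since C3' ends with two identical methyl groups. The step needs C3' over the bridge-bearing C1' in the second alkylation, carbon over oxygen, and a stop after two methyl groups: C1' is shielded by its heavily ortho-substituted benzyl group, the hydrogen-bonding solvent MeOH together with the soft electrophile MeI favours C-alkylation, and MeI is held near two equivalents. Ring A cannot interfere because both of its phenols are benzyl ethers, so it has no phenoxide to be C- or O-methylated and cannot expel ring B through an ortho-quinone methide, the base-induced bridge scission that free methylene-bis(phloroglucinols) undergo.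

**Step 7**
Reactants: 10 2-acetyl-6-{[2,4-bis(benzyloxy)-3-butanoyl-6-methoxyphenyl]methyl}-3,5-dihydroxy-4,4-dimethylcyclohexa-2,5-dien-1-one
Product: 11 2-acetyl-6-[(3-butanoyl-2,4-dihydroxy-6-methoxyphenyl)methyl]-3,5-dihydroxy-4,4-dimethylcyclohexa-2,5-dien-1-one
Conditions: H2 (1 atm), Pd/C (10 wt%), EtOAc, rt
Reagents that add atoms: none
Why: Catalytic hydrogenolysis of the two aryl benzyl ethers; the neutral medium should leave the chelated aryl ketone, the enolised triketone and the CH2 bridge untouched and keeps the free bisphenol away from base.

**Compound list**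

1 | 1-(2,4,6-trihydroxyphenyl)butan-1-one | CCCC(=O)c1c(O)cc(O)cc1O | starting material
2 | 1-(2,6-dihydroxy-4-methoxyphenyl)butan-1-one | CCCC(=O)c1c(O)cc(OC)cc1O | intermediate
3 | 3-butanoyl-2,4-dihydroxy-6-methoxybenzaldehyde | CCCC(=O)c1c(O)cc(OC)c(C=O)c1O | intermediate
4 | 2,4-bis(benzyloxy)-3-butanoyl-6-methoxybenzaldehyde | CCCC(=O)c1c(OCc2ccccc2)cc(OC)c(C=O)c1OCc1ccccc1 | intermediate
5 | 1-[2,6-bis(benzyloxy)-3-(hydroxymethyl)-4-methoxyphenyl]butan-1-one | CCCC(=O)c1c(OCc2ccccc2)cc(OC)c(CO)c1OCc1ccccc1 | intermediate
6 | 1-(2,4,6-trihydroxyphenyl)ethan-1-one | CC(=O)c1c(O)cc(O)cc1O | starting material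
7 | 1-{3-[(3-acetyl-2,4,6-trihydroxyphenyl)methyl]-2,6-bis(benzyloxy)-4-methoxyphenyl}butan-1-one | CCCC(=O)c1c(OCc2ccccc2)cc(OC)c(Cc2c(O)cc(O)c(C(C)=O)c2O)c1OCc1ccccc1 | intermediate
8 | iodomethane | CI | starting material
9 | 1-{3-[(3-acetyl-2,4,6-trihydroxy-5-methylphenyl)methyl]-2,6-bis(benzyloxy)-4-methoxyphenyl}butan-1-one | CCCC(=O)c1c(OCc2ccccc2)cc(OC)c(Cc2c(O)c(C)c(O)c(C(C)=O)c2O)c1OCc1ccccc1 | intermediate
10 | 2-acetyl-6-{[2,4-bis(benzyloxy)-3-butanoyl-6-methoxyphenyl]methyl}-3,5-dihydroxy-4,4-dimethylcyclohexa-2,5-dien-1-one | CCCC(=O)c1c(OCc2ccccc2)cc(OC)c(CC2=C(O)C(C)(C)C(O)=C(C(C)=O)C2=O)c1OCc1ccccc1 | intermediate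
11 | 2-acetyl-6-[(3-butanoyl-2,4-dihydroxy-6-methoxyphenyl)methyl]-3,5-dihydroxy-4,4-dimethylcyclohexa-2,5-dien-1-one | CCCC(=O)c1c(O)cc(OC)c(CC2=C(O)C(C)(C)C(O)=C(C(C)=O)C2=O)c1O | target

**Step count**

Total step count: 7. Longest linear sequence: 7 steps (1 → 11).

**Steps most likely to fail**

1. Step 6. Site control may be lost in the second methylation, with attack at the bridge-bearing C1' or on oxygen, and the dearomatised ring may take up a third methyl group. Fallback: set out from 6 and methylate it alone with MeI and NaOMe in MeOH, the established acylfilicinic acid preparation. This should give 2-acetyl-3,5-dihydroxy-4,4-dimethylcyclohexa-2,5-dien-1-one F1, which is freed of under- and over-methylated congeners while the molecule is still small. The remaining enol C–H of F1 is then benzylated with alcohol 5 under the acid catalysis of step 5 (pTsOH·H2O, MeCN, rt), a Friedel–Crafts-type alkylation of a vinylogous acid. The fallback rejoins the route at 10.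

2. Step 5. The benzylic cation may react twice with 6, may attack the free C–H of another ring A molecule and oligomerise, or the benzylation may reverse under acid. Fallback: set out from 5 and convert it with SOCl2 in CH2Cl2 at −20 °C into 1-[2,6-bis(benzyloxy)-3-(chloromethyl)-4-methoxyphenyl]butan-1-one F2, used crude. F2 then C-alkylates the phloroglucinolate of excess 6 under base (DBU, THF, 0 °C), an anionic SN2 benzylation in place of the cationic one. The fallback rejoins the route at 7.

3. Step 7. Hydrogenolysis may stall at the hindered ethers, or hydrogen may add to the aryl ketone. Fallback: set out from 10 and cleave both benzyl ethers without hydrogen, using BCl3 and pentamethylbenzene as cation scavenger in CH2Cl2 at −78 °C, then aqueous work-up. Both benzyl ethers sit ortho to the butanoyl carbonyl and should be cleaved readily, while the methyl ether, which is not next to a carbonyl, should survive. The fallback gives 11 directly and passes through no new compound (none F0).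

**Further compounds**

F1 | step 6 | 2-acetyl-3,5-dihydroxy-4,4-dimethylcyclohexa-2,5-dien-1-one | CC(=O)C1=C(O)C(C)(C)C(O)=CC1=O
F2 | step 5 | 1-[2,6-bis(benzyloxy)-3-(chloromethyl)-4-methoxyphenyl]butan-1-one | CCCC(=O)c1c(OCc2ccccc2)cc(OC)c(CCl)c1OCc1ccccc1
F0 | step 7 | none | none
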